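## Structural features

The target 16 is a 2,3-dihydro-1-benzofuran: a benzene ring (ring A) fused through C3a–C7a to an oxygen heterocycle (ring B: O1, C2, C3, C3a, C7a). Ring A carries a methoxy group at C7 (ortho to the ring oxygen) and an (E)-prop-1-enyl group at C5 (para to the ring oxygen). C2 bears a 3,4,5-trimethoxyphenyl group (ring C) and C3 a methyl group. C2 and C3 are adjacent stereocentres, both R, with aryl and methyl trans on ring B. The fragile points are the benzylic aryl ether bond O1–C2, which ionises under acid, and the propenyl styrene, which does not tolerate ozone, other oxidants or acid. All three rings are electron-rich, and the C3 hydrogen becomes labile whenever C2 is a carbonyl or cationic carbon. The trans arrangement is the more stable one and C2 can be set from a planar benzylic cation under the influence of C3, so the real difficulty is the absolute configuration of C3, a benzylic methine with no heteroatom handle. The key step exploits two facts: C3 is bonded to C3a, the only unsubstituted carbon ortho to the phenolic oxygen of ring A (C7 holds the methoxy group and C5, para, is occupied), and C2 can be stored as the near carbon of an alkene.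

## Logic of the disconnections

16 ⇒ 14 + 15. The C5–C(sp2) bond of the propenyl group is cut. The styrene cannot survive the alkene cleavage and the acid-mediated ring closure, whereas a bromine at C5 is inert to both, blocks the para position during the sigmatropic step and is exchanged last. The alkene geometry becomes a property of 15. The forward step must couple an electron-rich aryl bromide with retention of the E geometry and leave O1–C2 alone.

14 ⇒ 12. The O1–C2 bond is cut. C2 is benzylic to ring C and sits five atoms from the phenol oxygen, so closure through a C2 cation is natural and lets C3 dictate the trans relationship. Ring B and the C2 stereocentre are removed, and both C2 epimers of 12 become usable. The forward step must ionise C2 without proton loss or hydride shift from C3.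

12 ⇒ 9 + 11 (11 from 10). The bond between C2 and ring C is cut. This is the convergent cut: ring C arrives as an aryl nucleophile on a C2 at the aldehyde oxidation level. One stereocentre (C3) remains. The forward step needs addition to outrun enolisation of the transient aldehyde.

9 ⇒ 6. C2 is traced back to an alkene carbon, so the C=C bond of 6 is the latent C2 carbonyl. This places the alkene exactly where a [3,3] shift would leave it. The forward step must cleave the alkene without oxidising the electron-rich phenol; the cyclic hemiacetal form of the product shields the C3 hydrogen.

6 ⇒ 4 (key). The C3–C3a bond is cut and the aryl O–C bond restored, so the carbon stereocentre is exchanged for an oxygen-bearing one three atoms away. A C–O stereocentre on a symmetrical allyl unit is accessible by asymmetric catalysis, which a benzylic C–C stereocentre is not. The forward step must be concerted and suprafacial through a chair, at a single ortho site. Three design points are tightened in 4: the alkene must be geometrically pure E, bromine is kept as the para blocker, and a mild Lewis acid replaces strong heating. The S descriptor of 6 and the R descriptor of C3 in 16 denote the same spatial arrangement; only the CIP ranking of the C2 substituent changes. The R descriptor of 4 is the one that leads to it through the chair.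

4 ⇒ 2 + 3. The allylic O–C bond is cut. The 1,3-dimethylallyl unit is symmetrical, so both enantiomers of 2 converge on one allyl–palladium species and no regiochemical question exists. The forward step needs high enantioselection, no re-ionisation of the product and an aryl bromide that survives zerovalent palladium.

2 ⇒ 1. The carbonate O–C(=O) bond is cut. The carbonate is a leaving group that releases its own base, so the etherification needs no added base.

## Other disconnections considered

Alternative 1: Both bonds joining ring B to ring A are cut (C3–C3a and O1–C7a). Ring A would arrive as methyl 4-iodo-3-methoxybenzoate A1, and C2, C3 and ring C as the cis-epoxide (2R,3S)-2-methyl-3-(3,4,5-trimethoxyphenyl)oxirane A2. In a palladium/norbornene relay (Catellani type) the palladacycle from A1 would open A2 at the methyl-bearing carbon with inversion, and the alkoxide would then couple at the ipso carbon to give the ester A3.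
- In favour: ring B and two bonds form in one operation, and inversion at C3 with retention at C2 turns the cis-epoxide into the trans ring without a cation at C2. The methoxy group of A1 supplies the ortho substituent such relays need.
- Against: the epoxide is internal and benzylic. The palladacycle must attack a hindered secondary carbon next to a more easily ionised benzylic C–O bond, and Meinwald-type isomerisation of an electron-rich aryl epoxide is a plausible competitor. A2 needs its own asymmetric epoxidation, and the ester of A3 needs a partial reduction and an E-selective olefination, which reopens the alkene-geometry question.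
- Comparison: on convergence and on the number of operations that build ring B (one against three) this alternative is the better. On stereochemical logic it is the equal of the chosen plan, since both are stereospecific transfers from an oxygen-bearing stereocentre. On precedent for the substrate class, regiochemical risk and the end game it is weaker. The overall step count would be similar.

Alternative 2: Ring B is opened at O1–C2 and C2 is taken back to a ketone, giving the racemic protected ketone A4. Hydrogenation with RuCl2(xylBINAP)(DAIPEN) and KOt-Bu, with the alpha centre equilibrating, would give the (1R,2R)-alcohol A5.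
- In favour: one catalytic step sets both stereocentres from a racemate, with reagent control at C3 itself. For absolute stereocontrol this is at least the equal of, and arguably more dependable than, an etherification–rearrangement relay. The lability of the C3 hydrogen is turned to advantage.
- Against: A5 already has the target's arrangement at the carbinol carbon, so the ring must close with retention, through the benzylic cation or a double inversion. An SN2 closure would give the cis ring. The carbinol configuration is therefore not used, and the closure carries the same C3-erosion risk as step 6 below. The carbonyl group is flanked by a hindered alpha-aryl carbon, A4 needs two protections and a ketone alpha-arylation, and the unmasked C5 aldehyde needs an E-selective olefination.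
- Comparison: structurally it reaches the same open-chain type as 12. Mechanistically it is equally defensible. In step economy it is about one to two steps longer than the chosen plan, and the propenyl geometry is less secure than by coupling with 15.

Alternative 3: C2–C3 and O1–C2 are cut ([4+1]). The sulfone A6 would release the ortho-quinone methide A7 with Cs2CO3. The ylide from a chiral (3,4,5-trimethoxybenzyl)sulfonium salt such as A8 would add at the exocyclic carbon, and the phenoxide would displace the sulfide to give A9, which is identical with 14.
- In favour: it is the most convergent and shortest plan. One step forms ring B and both stereocentres and lands on the compound that precedes the target here. No cation at C2 and no oxidative cleavage are needed.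
- Against: A7 carries a methyl group on the exocyclic carbon. Such alkylidene quinone methides can tautomerise to ortho-vinylphenols by 1,5-hydrogen shift, and they are less electrophilic and less defined in geometry than the aryl-substituted cases for which asymmetric ylide annulations are best established. Facial control at C3 by a remote sulfonium stereocentre, with methyl as the only differentiating group, is uncertain, and a stoichiometric chiral sulfide is needed.
- Comparison: in step economy it is the better by about two steps, and its end point equals 14. In predictability of C3 the intramolecular chair transfer of the chosen plan is stronger. Trans selectivity should be comparable.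

Key step: step 3

Assumption: the (R,R) antipode of the bis(phosphinobenzamide) ligand is taken as the one that gives the (R)-ether 4; if the sense of induction is the reverse, the equally available (S,S) ligand is used and nothing else changes.

## Route

Step 1
Reactants: 1 racemic (E)-pent-3-en-2-ol
Product: 2 racemic methyl (E)-pent-3-en-2-yl carbonate
Conditions: ClCO2Me, pyridine, CH2Cl2, 0 °C → rt
Reagents that add atoms: methyl chloroformate, COC(=O)Cl
Why: Acylation of a secondary alcohol with a chloroformate (carbonate formation) is routine and does not touch the alkene. The stereocentre is left racemic on purpose because step 2 is enantioconvergent.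

Step 2
Reactants: 2 racemic methyl (E)-pent-3-en-2-yl carbonate; 3 4-bromo-2-methoxyphenol
Product: 4 4-bromo-2-methoxy-1-{[(2R,3E)-pent-3-en-2-yl]oxy}benzene
Conditions: Pd2(dba)3·CHCl3 (1 mol %), (1R,2R)-N,N'-cyclohexane-1,2-diylbis[2-(diphenylphosphanyl)benzamide] (3 mol %), CH2Cl2, rt
Reagents that add atoms: none
Why: Palladium-catalysed asymmetric allylic etherification (Tsuji–Trost reaction): zerovalent palladium ionises both enantiomers of 2 to the same symmetrical syn,syn-1,3-dimethylallyl unit on the metal, the methoxide released with CO2 deprotonates 3, and the chiral ligand pocket steers the phenoxide to one of the two enantiotopic termini, which sets the carbinol centre as R and keeps the alkene E. The termini are constitutionally identical, so regiochemistry is not an issue. The electron-rich aryl bromide should not undergo oxidative addition at room temperature with this ligand.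

Step 3
Reactants: 4 4-bromo-2-methoxy-1-{[(2R,3E)-pent-3-en-2-yl]oxy}benzene
Product: 6 4-bromo-2-methoxy-6-[(2S,3E)-pent-3-en-2-yl]phenol, via ortho-dienone 5 (not isolated)
Conditions: Eu(fod)3 (10 mol %; fod = 6,6,7,7,8,8,8-heptafluoro-2,2-dimethyloctane-3,5-dionate), CHCl3, 50 °C
Reagents that add atoms: none
Why: Eu(fod)3 binds the ether oxygen (the neighbouring methoxy group can act as a second donor) and the aryl allyl ether undergoes a concerted, suprafacial [3,3]-sigmatropic shift (aromatic Claisen rearrangement) in which the O–C2' bond of the pentenyl unit breaks while C4' bonds to the free ortho carbon, the future C3–C3a bond; the ortho-dienone 5 then tautomerises to the phenol 6. The closest known reaction type is the lanthanide-promoted aromatic Claisen rearrangement of enantioenriched aryl sec-allyl ethers with 1,3-chirality transfer. No ring is closed; the six-membered array exists only in the transition state. The new stereocentre (C3 of the target) is controlled by the carbinol stereocentre of 4 through a chair transition state with the carbinol methyl group pseudo-equatorial, which delivers the aryl carbon to the alkene face from which the oxygen departs, turns the (R,E)-ether into the (S,E)-product and makes the new alkene E; the ring stereocentre of 5 disappears on enolisation. Site selectivity is secured by the substrate: the second ortho carbon carries the methoxy group and the para carbon carries bromine, so a shift to the methoxy-bearing carbon can only revert. Fidelity of the transfer requires a geometrically pure (E)-alkene (a Z ether would transfer in the opposite sense) and a concerted pathway, which the mild Lewis acid at 50 °C should favour over C–O heterolysis and over the thermal ene/retro-ene scrambling known as the abnormal Claisen rearrangement.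

Step 4
Reactants: 6 4-bromo-2-methoxy-6-[(2S,3E)-pent-3-en-2-yl]phenol
Product: 9 (3R)-5-bromo-7-methoxy-3-methyl-2,3-dihydro-1-benzofuran-2-ol (mixture of C2 anomers), via ozonide 7 (not isolated), via hydroxy aldehyde 8 (not isolated)
Conditions: O3, CH2Cl2, −78 °C (Sudan Red 7B end point); then PPh3, −78 °C → rt
Reagents that add atoms: ozone, [O-][O+]=O
Why: Ozonolysis with reductive work-up: the 1,2-disubstituted alkene should react far faster than the bromo-substituted phenol ring when the ozone dose is limited by the indicator dye; PPh3 reduces the ozonide 7, and the aldehyde 8 is trapped by the ortho phenol as the five-membered hemiacetal 9. C3 is untouched, and the hemiacetal form keeps its hydrogen from enolising. A periodate-based cleavage is avoided because periodate oxidises 2-methoxyphenols to ortho-quinones.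

Step 5
Reactants: 9 (3R)-5-bromo-7-methoxy-3-methyl-2,3-dihydro-1-benzofuran-2-ol; 10 5-bromo-1,2,3-trimethoxybenzene
Product: 12 (2R)-2-(5-bromo-2-hydroxy-3-methoxyphenyl)-1-(3,4,5-trimethoxyphenyl)propan-1-ol (mixture of C1 epimers), via 3,4,5-trimethoxyphenylmagnesium bromide 11 (not isolated)
Conditions: 10, Mg (I2 cat.), THF, rt → 45 °C; then 9 (0.33 equiv), THF, −78 → 0 °C; aq. NH4Cl
Reagents that add atoms: none
Why: Grignard addition to a lactol: the first equivalent of 11 deprotonates 9, which opens to the magnesium phenoxide of aldehyde 8, and a further equivalent adds to the carbonyl group; the new carbinol centre need not be controlled because step 6 erases it. Low temperature should favour 1,2-addition over enolisation, and an aryl Grignard reagent does not exchange with the aryl bromide of ring A under these conditions.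

Step 6
Reactants: 12 (2R)-2-(5-bromo-2-hydroxy-3-methoxyphenyl)-1-(3,4,5-trimethoxyphenyl)propan-1-ol
Product: 14 (2R,3R)-5-bromo-7-methoxy-3-methyl-2-(3,4,5-trimethoxyphenyl)-2,3-dihydro-1-benzofuran, via benzylic cation 13 (not isolated)
Conditions: TsOH·H2O (10 mol %), 4 Å MS, CH2Cl2, 0 °C → rt
Reagents that add atoms: none
Why: Acid-catalysed dehydrative etherification (SN1): loss of water gives the benzylic cation 13, stabilised by ring C, which the neighbouring phenol oxygen captures in a five-membered ring closure, so both epimers of 12 converge. C2 is set by C3 (substrate control): attack on the face that puts ring C anti to the C3 methyl group gives the trans ring, and reversible ionisation of O1–C2 under the same conditions should funnel any cis isomer to the more stable trans product.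

Step 7
Reactants: 14 (2R,3R)-5-bromo-7-methoxy-3-methyl-2-(3,4,5-trimethoxyphenyl)-2,3-dihydro-1-benzofuran; 15 potassium (E)-prop-1-enyltrifluoroborate
Product: 16 (2R,3R)-7-methoxy-3-methyl-5-[(E)-prop-1-enyl]-2-(3,4,5-trimethoxyphenyl)-2,3-dihydro-1-benzofuran
Conditions: PdCl2(dppf)·CH2Cl2 (5 mol %; dppf = 1,1'-bis(diphenylphosphino)ferrocene), Cs2CO3 (3 equiv), THF–H2O (9:1), 70 °C
Reagents that add atoms: none
Why: Suzuki–Miyaura cross-coupling of an aryl bromide with a potassium alkenyltrifluoroborate proceeds with retention of the alkene geometry, so the E configuration is supplied by 15. The basic medium leaves the O1–C2 benzylic ether and both stereocentres untouched.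

## Compound list

1 | racemic (E)-pent-3-en-2-ol | C/C=C/C(C)O | starting material
2 | racemic methyl (E)-pent-3-en-2-yl carbonate | C/C=C/C(C)OC(=O)OC | intermediate
3 | 4-bromo-2-methoxyphenol | COc1cc(Br)ccc1O | starting material
4 | 4-bromo-2-methoxy-1-{[(2R,3E)-pent-3-en-2-yl]oxy}benzene | COc1cc(Br)ccc1O[C@H](C)/C=C/C | intermediate
5 | (6S)-4-bromo-2-methoxy-6-[(2S,3E)-pent-3-en-2-yl]cyclohexa-2,4-dien-1-one | COC1=CC(Br)=C[C@@H](C1=O)[C@@H](C)/C=C/C | intermediate
6 | 4-bromo-2-methoxy-6-[(2S,3E)-pent-3-en-2-yl]phenol | COc1cc(Br)cc(c1O)[C@@H](C)/C=C/C | intermediate
7 | 3-[(1R)-1-(5-bromo-2-hydroxy-3-methoxyphenyl)ethyl]-5-methyl-1,2,4-trioxolane (mixture of trioxolane diastereomers) | COc1cc(Br)cc([C@@H](C)C2OOC(C)O2)c1O | intermediate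
8 | (2R)-2-(5-bromo-2-hydroxy-3-methoxyphenyl)propanal | COc1cc(Br)cc([C@@H](C)C=O)c1O | intermediate
9 | (3R)-5-bromo-7-methoxy-3-methyl-2,3-dihydro-1-benzofuran-2-ol (mixture of C2 anomers) | Brc1cc(OC)c2c(c1)[C@@H](C)C(O)O2 | intermediate
10 | 5-bromo-1,2,3-trimethoxybenzene | COc1cc(Br)cc(OC)c1OC | starting material
11 | 3,4,5-trimethoxyphenylmagnesium bromide | COc1cc([Mg]Br)cc(OC)c1OC | intermediate
12 | (2R)-2-(5-bromo-2-hydroxy-3-methoxyphenyl)-1-(3,4,5-trimethoxyphenyl)propan-1-ol (mixture of C1 epimers) | COc1cc(Br)cc([C@@H](C)C(O)c2cc(OC)c(OC)c(OC)c2)c1O | intermediate
13 | (2S)-2-(5-bromo-2-hydroxy-3-methoxyphenyl)-1-(3,4,5-trimethoxyphenyl)propan-1-ylium (benzylic cation; same spatial arrangement at the methyl-bearing carbon as in 12) | COc1cc(Br)cc([C@@H](C)[CH+]c2cc(OC)c(OC)c(OC)c2)c1O | intermediate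
14 | (2R,3R)-5-bromo-7-methoxy-3-methyl-2-(3,4,5-trimethoxyphenyl)-2,3-dihydro-1-benzofuran | Brc1cc(OC)c2c(c1)[C@@H](C)[C@H](c1cc(OC)c(OC)c(OC)c1)O2 | intermediate
15 | potassium (E)-prop-1-enyltrifluoroborate | C/C=C/[B-](F)(F)F.[K+] | starting material
16 | (2R,3R)-7-methoxy-3-methyl-5-[(E)-prop-1-enyl]-2-(3,4,5-trimethoxyphenyl)-2,3-dihydro-1-benzofuran | C/C=C/c1cc(OC)c2c(c1)[C@@H](C)[C@H](c1cc(OC)c(OC)c(OC)c1)O2 | target

## Step count and least certain steps

Total: 7 steps. Longest linear sequence: 7 steps (1 → 2 → 4 → 6 → 9 → 12 → 14 → 16); 11 is generated from 10 inside step 5. Enantiomeric purity should be checked at 4 and at 6, and raised at a crystalline later stage if needed.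

**Step 3 (key step).** The most likely failure is incomplete chirality transfer. It could arise from Lewis-acid-induced heterolysis of the secondary allylic C–O bond followed by ion-pair recombination, from a competing boat transition state, or, if more forcing conditions are needed, from ene/retro-ene scrambling at the new stereocentre. The fallback replaces chirality transfer by resolution. It sets out from 6 of insufficient enantiomeric purity and returns to 6. The phenol is acylated with (1S)-camphanic chloride (Et3N, DMAP cat., CH2Cl2) to give the diastereomeric esters 4-bromo-2-methoxy-6-[(2S,3E)-pent-3-en-2-yl]phenyl (1S,4R)-camphanate F1 and 4-bromo-2-methoxy-6-[(2R,3E)-pent-3-en-2-yl]phenyl (1S,4R)-camphanate F2. These are separated by crystallisation or chromatography, and F1 is cleaved with K2CO3 in methanol to return enantiopure 6.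

**Step 2.** The likely failures are modest enantioselection with the small, symmetrical 1,3-dimethylallyl unit and erosion by re-ionisation of the product ether (phenoxide as leaving group) if the reaction is left too long. The fallback changes the source of chirality. It sets out from 1 and returns at 4. Lipase-mediated kinetic resolution of 1 (Candida antarctica lipase B, vinyl acetate, hexane) should leave (S)-(E)-pent-3-en-2-ol F3 unreacted and convert the other enantiomer into (R)-(E)-pent-3-en-2-yl acetate F4, following the usual enantiopreference of lipases for secondary alcohols. After separation, F3 is coupled with 3 under Mitsunobu conditions (PPh3, DIAD, toluene, 0 °C), which should give 4 with inversion.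

**Step 4.** The likely failures are oxidation of the electron-rich phenol ring by excess ozone and acid-promoted dehydration of the lactol to the aromatic benzofuran during isolation, which would destroy C3. The fallback masks the phenol so that a periodate cleavage becomes safe. It sets out from 6 and returns at 12. Silylation (TBSCl, imidazole, DMF) gives tert-butyl{4-bromo-2-methoxy-6-[(2S,3E)-pent-3-en-2-yl]phenoxy}dimethylsilane F5. Lemieux–Johnson cleavage (OsO4 cat., NaIO4, 2,6-lutidine, dioxane–H2O) gives (2R)-2-{5-bromo-2-[(tert-butyldimethylsilyl)oxy]-3-methoxyphenyl}propanal F6, to be used at once. Addition of 11 at −78 °C gives (2R)-2-{5-bromo-2-[(tert-butyldimethylsilyl)oxy]-3-methoxyphenyl}-1-(3,4,5-trimethoxyphenyl)propan-1-ol F7, and Bu4NF in THF removes the silyl group to give 12.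

**Step 6.** The likely failures are loss of the C3 proton from the cation (E1 elimination) or a 1,2-hydride shift from C3 to C2, either of which would erase the C3 configuration, and incomplete trans selectivity. The fallback avoids the cation. It sets out from 12 and returns at 14. The C1 epimers are separated by chromatography into (1S,2R)-2-(5-bromo-2-hydroxy-3-methoxyphenyl)-1-(3,4,5-trimethoxyphenyl)propan-1-ol F8, expected to predominate if step 5 follows the Felkin–Anh model, and the (1R,2R)-epimer F9. F8 is closed under Mitsunobu conditions (PPh3, DIAD, THF, 0 °C): intramolecular SN2 displacement by the phenol with inversion at C1 should give trans 14 directly. F9 is set aside, since the same conditions would convert it into the cis ring.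

## Further compounds

F1 | step 3 | 4-bromo-2-methoxy-6-[(2S,3E)-pent-3-en-2-yl]phenyl (1S,4R)-4,7,7-trimethyl-3-oxo-2-oxabicyclo[2.2.1]heptane-1-carboxylate | COc1cc(Br)cc([C@@H](C)/C=C/C)c1OC(=O)[C@@]12CC[C@@](C)(C(=O)O1)C2(C)C
F2 | step 3 | 4-bromo-2-methoxy-6-[(2R,3E)-pent-3-en-2-yl]phenyl (1S,4R)-4,7,7-trimethyl-3-oxo-2-oxabicyclo[2.2.1]heptane-1-carboxylate | COc1cc(Br)cc([C@H](C)/C=C/C)c1OC(=O)[C@@]12CC[C@@](C)(C(=O)O1)C2(C)C
F3 | step 2 | (S)-(E)-pent-3-en-2-ol | O[C@@H](C)/C=C/C
F4 | step 2 | (R)-(E)-pent-3-en-2-yl acetate | CC(=O)O[C@H](C)/C=C/C
F5 | step 4 | tert-butyl{4-bromo-2-methoxy-6-[(2S,3E)-pent-3-en-2-yl]phenoxy}dimethylsilane | COc1cc(Br)cc([C@@H](C)/C=C/C)c1O[Si](C)(C)C(C)(C)C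
F6 | step 4 | (2R)-2-{5-bromo-2-[(tert-butyldimethylsilyl)oxy]-3-methoxyphenyl}propanal | COc1cc(Br)cc([C@@H](C)C=O)c1O[Si](C)(C)C(C)(C)C
F7 | step 4 | (2R)-2-{5-bromo-2-[(tert-butyldimethylsilyl)oxy]-3-methoxyphenyl}-1-(3,4,5-trimethoxyphenyl)propan-1-ol (mixture of C1 epimers) | COc1cc(Br)cc([C@@H](C)C(O)c2cc(OC)c(OC)c(OC)c2)c1O[Si](C)(C)C(C)(C)C
F8 | step 6 | (1S,2R)-2-(5-bromo-2-hydroxy-3-methoxyphenyl)-1-(3,4,5-trimethoxyphenyl)propan-1-ol | COc1cc(Br)cc([C@@H](C)[C@H](O)c2cc(OC)c(OC)c(OC)c2)c1O
F9 | step 6 | (1R,2R)-2-(5-bromo-2-hydroxy-3-methoxyphenyl)-1-(3,4,5-trimethoxyphenyl)propan-1-ol | COc1cc(Br)cc([C@@H](C)[C@@H](O)c2cc(OC)c(OC)c(OC)c2)c1O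
A1 | alternative 1 | methyl 4-iodo-3-methoxybenzoate | COC(=O)c1ccc(I)c(OC)c1
A2 | alternative 1 | (2R,3S)-2-methyl-3-(3,4,5-trimethoxyphenyl)oxirane (cis) | C[C@H]1O[C@H]1c1cc(OC)c(OC)c(OC)c1
A3 | alternative 1 | methyl (2R,3R)-7-methoxy-3-methyl-2-(3,4,5-trimethoxyphenyl)-2,3-dihydro-1-benzofuran-5-carboxylate | COC(=O)c1cc(OC)c2c(c1)[C@@H](C)[C@H](c1cc(OC)c(OC)c(OC)c1)O2
A4 | alternative 2 | racemic 2-[5-(1,3-dioxolan-2-yl)-3-methoxy-2-(methoxymethoxy)phenyl]-1-(3,4,5-trimethoxyphenyl)propan-1-one | COCOc1c(OC)cc(C2OCCO2)cc1C(C)C(=O)c1cc(OC)c(OC)c(OC)c1
A5 | alternative 2 | (1R,2R)-2-[5-(1,3-dioxolan-2-yl)-3-methoxy-2-(methoxymethoxy)phenyl]-1-(3,4,5-trimethoxyphenyl)propan-1-ol | COCOc1c(OC)cc(C2OCCO2)cc1[C@@H](C)[C@@H](O)c1cc(OC)c(OC)c(OC)c1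
A6 | alternative 3 | racemic 4-bromo-2-methoxy-6-[1-(4-methylbenzenesulfonyl)ethyl]phenol | COc1cc(Br)cc(C(C)S(=O)(=O)c2ccc(C)cc2)c1O
A7 | alternative 3 | 4-bromo-6-ethylidene-2-methoxycyclohexa-2,4-dien-1-one (ortho-quinone methide, alkene geometry open) | CC=C1C=C(Br)C=C(OC)C1=O
A8 | alternative 3 | (2R,5R)-2,5-dimethyl-1-[(3,4,5-trimethoxyphenyl)methyl]thiolan-1-ium tetrafluoroborate (one antipode shown; the antipode required is open) | C[C@@H]1CC[C@@H](C)[S+]1Cc1cc(OC)c(OC)c(OC)c1.F[B-](F)(F)F
A9 | alternative 3 | (2R,3R)-5-bromo-7-methoxy-3-methyl-2-(3,4,5-trimethoxyphenyl)-2,3-dihydro-1-benzofuran (identical with 14) | Brc1cc(OC)c2c(c1)[C@@H](C)[C@H](c1cc(OC)c(OC)c(OC)c1)O2
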